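## Analysis of the target

Iridal (21) is a monocyclic seco-triterpenoid with one cyclohexane ring, C6–C11 in iridal numbering (C1 aldehyde, C2 its α-carbon, C3–C5 the hydroxypropyl arm with C3 the carbinol, C12–C24 the homofarnesyl chain). The ring holds three contiguous stereocentres: C6 (R, tertiary), C11 (S, quaternary, methyl plus homofarnesyl) and C10 (S, tertiary carbinol). The C10 hydroxyl, the C11 methyl and the C6 arm lie on one face; the C10 methyl and the homofarnesyl chain lie on the other. The exocyclic C7=C2 alkene is tetrasubstituted and Z, with the formyl group cis to C6, and the chain carries two E-trisubstituted alkenes and a prenyl end. Sensitive points are the enal (E/Z isomerisation, and γ-deprotonation at C6 that would epimerise or deconjugate), the tertiary alcohol (ionisation), and the polyene (acid-induced cationic cyclisation, electrophilic oxidants). The difficulty lies in the two adjacent fully substituted carbons C10 and C11 next to C6, in an alkene geometry that no neighbouring hydrogen can direct, and in telling five or six alkenes apart. The strategy rests on one observation: C9–C10(O)–C11(CH3)(C12…) is C1–C2–C3(CH3)(C4…) of geranylgeraniol (1). Its 2,3-epoxide therefore already carries the C10 oxygen, the C11 methyl and the whole chain with the right alkene geometry, and it makes C11 an electrophile of defined configuration that C6 can attack to close the ring. The relative configuration of the ring (equatorial C10 oxygen, axial C11 methyl, equatorial C6 arm) is what anti opening of a trans-epoxide through a chair delivers.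

## Retrosynthetic reasoning

**21 from 19.** The aldehyde carbon C1 is traced back to a nitrile. A cyano group is the slimmest carbonyl surrogate, it survives a methyl nucleophile and a borane, and one hydride reduction at the very end reveals the enal without any alcohol oxidation that would have to distinguish C1 from C3.

**19 from 17.** The C3–O bond is cut. The hydroxypropyl arm is carried as an allyl group, inert to everything before, and is unmasked by anti-Markovnikov hydration of the only monosubstituted alkene.

**17 from 16, and 16 from 15.** The C10–CH3 bond is cut to ketone 16, which comes from the secondary alcohol 15 by oxidation. The C10 oxygen arrives from the epoxide on a CH carbon, so the methyl group has to be added afterwards, from the face opposite to the C11 methyl and the C6 arm.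

**15 from 12 and 13.** The C7=C2 bond is cut. Phosphonate 13 brings C1, C2 and the C2 methyl in one piece. The forward reaction has to place the cyano group, not the methyl group, next to the branched C6.

**12 from 10 (key disconnection).** The C6–C11 bond is cut. A 4-hydroxycyclohexanone whose carbinol carbon sits beside a quaternary carbon is the retron of an epoxide opened at its tertiary carbon by the α-carbon of a ketone. This cut is chosen because C11 is the only all-carbon stereocentre, and forming it by inversion at an enantiopure oxirane carbon is stereospecific. The same event closes the ring and sets C6. The ketone must be present as a regio-defined enol derivative pointing towards C6, which is why 10 is an enol silane.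

**10 from 9 and 7.** The C5–C4 bond is cut. Conjugate addition of the vinyl group of 7 to enone 9, with the enolate trapped on oxygen, is the only simple way to obtain the enol silane towards C6 and not C8, and it also fixes the enol geometry.

**9 from 6 and 7; 6 from 3 and 4.** The C6–C7 bond is cut by acyl substitution on Weinreb amide 6. The C8–C9 bond is cut by alkylation of enolate 5, made from 4, with triflate 3. Both are standard and leave the epoxide alone.

**3 from 2, 2 from 1.** Sulfonylation of epoxy alcohol 2, and catalytic asymmetric epoxidation of the allylic alcohol 1, which is the source of all absolute configuration.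

## Alternatives that were turned down

**Alternative 1:** The C10–C11 bond is cut, leading to the acyclic keto enoate A1. In the forward step SmI2 reduces the methyl ketone of A1 to a ketyl whose carbon adds 6-exo-trig to the β-carbon of the enoate and gives cyclohexanol A2.
- For: the tertiary carbinol with its methyl group and the quaternary C11 are made in one step, and ketyl–olefin closures usually place the hydroxyl trans to the ester arm, which is the iridal relationship. On C10 this route is stronger than the chosen one, which needs an oxidation and a face-selective methyl addition.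
- Against: A1 must be assembled enantiopure with the C6 and C7 stereocentres on an open chain. The two-carbon ester arm of A2 still has to be grown into the thirteen-carbon chain, with two E-trisubstituted alkenes made one by one. The C7 silyl ether must then be oxidised and olefinated just as in the chosen route.
- Comparison: the chosen route takes the whole chain and both C10/C11 configurations from one commercial polyprenol and one catalytic asymmetric step, and is far shorter.

**Alternative 2:** The C11–C12 and C6–C5 bonds are cut, leading to enone A3 and homofarnesyl iodide A4. A homofarnesyl copper nucleophile made from A4 adds to C11 of A3 and the enolate is allylated at C6 to give A5.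
- For: the route is convergent, and A5 is the C10-methylated counterpart of 12, so the endgame is two steps shorter and has no facial question at C10. On these points it is stronger.
- Against: the β-carbon of A3 is already disubstituted and sits beside the fully substituted C10, which is a very slow case for cuprate addition. The face of attack has to be chosen by the difference between CH3 and OSiEt3 on C10, which is small. A3 needs its own asymmetric synthesis and A4 a homologation from farnesol, used in stoichiometric amount.
- Comparison: the chosen route sets C11 by stereospecific inversion and does not depend on discriminating two similar groups.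

**Alternative 3:** The C6–C7 bond is cut, leading to the Z-enol triflate A6. Zerovalent palladium inserts into the C–OTf bond, the alkenylpalladium adds 6-exo across C6=C5, and the metal walks to C3 and leaves as the aldehyde A7.
- For: the alkene geometry is passed on stereospecifically from the enol triflate. This is stronger than the chosen route, where geometry rests on a steric preference in an olefination. The C3 oxygen also arrives without a hydroboration.
- Against: A6 needs the C10/C11 pair, including the quaternary carbon, built in an open chain without an obvious source. C6 is set in a migratory insertion next to a quaternary carbon with uncertain facial control. C1 (ester) and C3 (aldehyde) emerge with their oxidation levels the wrong way round, and C10 is still secondary.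
- Comparison: the chosen route is shorter, needs the same C10 adjustment, and concentrates its risk in one step.

Key step: step 6

Remark 1: enol silane 10 is taken as the (Z)-isomer (silyloxy group cis to C5), because a chair transition state turns this geometry, not the (E) one, into the C6 configuration of iridal.
Remark 2: 12 is formulated as the free C10 alcohol; any C10 silyl ether formed by silyl transfer is cleaved in the aqueous work-up.
Homofarnesyl = (3E,7E)-4,8,12-trimethyltrideca-3,7,11-trien-1-yl.

## Route

**Step 1**
Reactants: 1 (2E,6E,10E)-geranylgeraniol
Product: 2 (2S,3S)-2,3-epoxygeranylgeraniol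
Conditions: Ti(OiPr)4 (cat.), L-(+)-diethyl tartrate, t-BuOOH, 4 Å MS, CH2Cl2, −20 °C
Reagents that add atoms: tert-butyl hydroperoxide, CC(C)(C)OO
Why: Sharpless asymmetric epoxidation; only the allylic alcohol alkene binds to titanium, and the L-(+)-tartrate delivers oxygen to the face that gives the (2S,3S)-epoxide, as with geraniol. This fixes the C10 oxygen and the configuration of the future C11.

**Step 2**
Reactants: 2 (2S,3S)-2,3-epoxygeranylgeraniol
Product: 3 (2S,3S)-2,3-epoxygeranylgeranyl trifluoromethanesulfonate
Conditions: Tf2O, 2,6-lutidine, CH2Cl2, −78 °C; cold aqueous wash, used at once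
Reagents that add atoms: trifluoromethanesulfonic anhydride, O=S(=O)(OS(=O)(=O)C(F)(F)F)C(F)(F)F
Why: O-sulfonylation of a primary alcohol under buffered conditions; epoxy triflates of this type are stable enough at low temperature to be alkylated directly. No stereocentre is touched.

**Step 3**
Reactants: 3 (2S,3S)-2,3-epoxygeranylgeranyl trifluoromethanesulfonate; 4 N-methoxy-N-methylacetamide
Product: 6 (4S,5S,8E,12E)-4,5-epoxy-N-methoxy-N,5,9,13,17-pentamethyloctadeca-8,12,16-trienamide, via lithium enolate 5 (not isolated)
Conditions: 4, LiN(i-Pr)2, THF, −78 °C; then 3, −78 → −40 °C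
Reagents that add atoms: lithium diisopropylamide, CC(C)[N-]C(C)C.[Li+] (lithium held only in intermediate 5)
Why: SN2 C-alkylation of a lithium amide enolate by a primary triflate, which forms C8–C9. The triflate reacts far faster than the trisubstituted epoxide, so the oxirane and its two stereocentres are carried through unchanged.

**Step 4**
Reactants: 6 epoxy Weinreb amide; 7 vinylmagnesium bromide
Product: 9 (6S,7S,10E,14E)-6,7-epoxy-7,11,15,19-tetramethylicosa-1,10,14,18-tetraen-3-one, via chelated magnesium hemiaminal 8 (not isolated)
Conditions: 7, THF, −20 → 0 °C; inverse quench into cold aq. citric acid/Et2O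
Reagents that add atoms: none
Why: Weinreb ketone synthesis; the five-membered magnesium chelate 8 stops the addition at the ketone stage. The cold acidic inverse quench protonates the released N,O-dimethylhydroxylamine so that it cannot add to the vinyl ketone, and the short contact spares the epoxide.

**Step 5**
Reactants: 9 epoxy vinyl ketone; 7 vinylmagnesium bromide
Product: 10 (4Z,8S,9S,12E,16E)-8,9-epoxy-9,13,17,21-tetramethyl-5-(trimethylsilyloxy)docosa-1,4,12,16,20-pentaene
Conditions: 7, CuBr·SMe2 (10 mol %), Me3SiCl, HMPA, THF, −78 °C; Et3N, pentane, cold aq. NaHCO3; used crude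
Reagents that add atoms: chlorotrimethylsilane, C[Si](C)(C)Cl
Why: Copper-catalysed, chlorosilane-accelerated conjugate addition of a Grignard reagent with in-situ O-silylation; the enol silane is formed only towards C6. Addition through the s-cis enone conformer, the usual course for acyclic alkyl vinyl ketones under these conditions, places oxygen cis to C5 and gives the (Z)-isomer. The trisubstituted epoxide is inert to the copper reagent at −78 °C.

**Step 6**
Reactants: 10 (Z)-epoxy enol silane
Product: 12 (2S,3S,4S)-4-hydroxy-3-methyl-2-(prop-2-enyl)-3-[(3E,7E)-4,8,12-trimethyltrideca-3,7,11-trienyl]cyclohexan-1-one, via aluminium alkoxide 11 (not isolated)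
Conditions: MeAlCl2, CH2Cl2, −78 °C; Et3N/MeOH, then aq. NaHCO3
Reagents that add atoms: methylaluminium dichloride, C[Al](Cl)Cl (aluminium, methyl and one chlorine held only in intermediate 11)
Why: MeAlCl2 binds the oxirane oxygen, the C11–O bond lengthens because C11 is tertiary, and the enol silane attacks C11 through C6 from the side opposite to the departing oxygen; the silyloxocarbenium ion at C7 then loses Me3Si to chloride and leaves the ketone, while the C10 oxygen is held as alkoxide 11 until work-up. The closest known reaction type is the Lewis acid-promoted, epoxide-initiated cation–olefin cyclisation with an enol silane as terminating nucleophile, here in its monocyclic form and with the regiochemistry of epoxide opening seen in oxidosqualene cyclisation. The ring C6–C11 closes 6-endo with respect to the epoxide (both oxirane carbons end in the ring) and endo with respect to the enol double bond. C11 is fixed by stereospecific inversion at the oxirane carbon, so its methyl group ends cis to the C10 oxygen, which keeps its configuration and sits equatorial. C6 is set by the enol geometry read through a chair: the substituent cis to the enol oxygen, the allyl CH2 of (Z)-10, becomes equatorial and trans to the homofarnesyl chain, and the hydrogen cis to C8 becomes axial. The step needs C–O cleavage at C11 and not 5-exo attack at C10, carbon and not oxygen attack of the enol silane, and no interference by the chain alkenes. These are secured by the cation-stabilising tertiary C11, by the much higher π-nucleophilicity of an enol silane than of a trisubstituted alkene, and by the fact that the nearest chain alkene could only close a four- or five-membered ring against its own polarisation; low temperature and short reaction time are meant to outrun hydride shift in the activated epoxide.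

**Step 7**
Reactants: 12 hydroxy ketone; 13 diethyl (1-cyanoethyl)phosphonate
Product: 15 (2Z)-2-[(2R,3S,4S)-4-hydroxy-3-methyl-2-(prop-2-enyl)-3-homofarnesylcyclohexylidene]propanenitrile, via sodium phosphonate carbanion 14 (not isolated)
Conditions: 13 (slight excess over base), NaH, THF, 0 °C; then 12, 0 → 65 °C
Reagents that add atoms: sodium hydride, [Na+].[H-] (sodium held only in intermediate 14)
Why: Horner–Wadsworth–Emmons olefination with a cyano-stabilised phosphonate, which is small enough for an α-branched cyclohexanone. With the equatorial C10 hydroxyl holding the chair in which the C6 allyl group is equatorial, the linear cyano group and not the methyl group is expected to take the position cis to C6, giving the Z-alkene. Keeping the phosphonate in excess over NaH leaves no base strong enough to deprotonate the alcohol or the γ-position C6.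

**Step 8**
Reactants: 15 hydroxy nitrile
Product: 16 (2Z)-2-[(2R,3S)-3-methyl-4-oxo-2-(prop-2-enyl)-3-homofarnesylcyclohexylidene]propanenitrile
Conditions: Dess–Martin periodinane, NaHCO3, CH2Cl2, 0 °C → rt
Reagents that add atoms: none
Why: Dess–Martin oxidation of a secondary alcohol under buffered, non-acidic conditions; the alkenes and the nitrile are inert and C6 is not α to the new ketone.

**Step 9**
Reactants: 16 keto nitrile
Product: 17 (2Z)-2-[(2R,3S,4S)-4-hydroxy-3,4-dimethyl-2-(prop-2-enyl)-3-homofarnesylcyclohexylidene]propanenitrile
Conditions: MeLi, CeCl3 (MeCeCl2 preformed), THF, −78 °C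
Reagents that add atoms: methyllithium, C[Li]
Why: Organocerium 1,2-addition; MeCeCl2 is nucleophilic but weakly basic, so it adds to the hindered, enolisable C10 ketone without touching the γ-hydrogen at C6, and much faster than to the tetrasubstituted conjugated nitrile. One face of the carbonyl carries both the C11 methyl (vicinal) and the C6 allyl group (1,3-related): in the chair with axial C11 methyl, equatorial attack is blocked, and in the flipped chair the syn-axial allyl blocks axial attack. The methyl group should therefore enter from the chain face, leaving the hydroxyl cis to the C11 methyl and the C6 arm.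

**Step 10**
Reactants: 17 tertiary alcohol
Product: 19 (2Z)-2-[(2R,3S,4S)-4-hydroxy-2-(3-hydroxypropyl)-3,4-dimethyl-3-homofarnesylcyclohexylidene]propanenitrile, via B-alkyl-9-BBN adduct 18 (not isolated)
Conditions: 9-BBN, THF, 0 °C → rt; NaBO3·4H2O, H2O, rt
Reagents that add atoms: 9-borabicyclo[3.3.1]nonane, B1C2CCCC1CCC2 (boron and bicycle held only in intermediate 18); sodium perborate, [Na+].[O-]OB=O (oxygen of the new hydroxyl)
Why: Hydroboration–oxidation; 9-BBN adds to the monosubstituted alkene far faster than to trisubstituted or tetrasubstituted ones and places boron on the terminal carbon C3. Perborate oxidises the C–B bond near neutral pH, which avoids the hydration and epoxidation that alkaline peroxide can cause with a conjugated nitrile.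

**Step 11**
Reactants: 19 nitrile diol
Product: 21 iridal, via N-aluminio aldimine 20 (not isolated)
Conditions: i-Bu2AlH (excess), toluene, −78 → −40 °C; aq. potassium sodium tartrate, then dilute aq. tartaric acid, 0 °C
Reagents that add atoms: diisobutylaluminium hydride, CC(C)C[AlH]CC(C)C (aluminium held only in intermediate 20); water, O (aldehyde oxygen)
Why: Partial reduction of a nitrile; one hydride adds to give the N-aluminated aldimine 20, which resists further reduction and is hydrolysed to the aldehyde on mild acidic work-up. The two hydroxyl groups only consume reagent, and the alkene geometry is not involved in the reduction; the Z-enal, with the small formyl hydrogen facing C6, is also expected to be the less strained isomer.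

## Compound list

1 | (2E,6E,10E)-geranylgeraniol | CC(C)=CCC/C(C)=C/CC/C(C)=C/CC/C(C)=C/CO | starting material
2 | (2S,3S)-2,3-epoxygeranylgeraniol | CC(C)=CCC/C(C)=C/CC/C(C)=C/CC[C@]1(C)O[C@H]1CO | intermediate
3 | (2S,3S)-2,3-epoxygeranylgeranyl trifluoromethanesulfonate | CC(C)=CCC/C(C)=C/CC/C(C)=C/CC[C@]1(C)O[C@H]1COS(=O)(=O)C(F)(F)F | intermediate
4 | N-methoxy-N-methylacetamide | CC(=O)N(C)OC | starting material
5 | lithium enolate of N-methoxy-N-methylacetamide | C=C(O[Li])N(C)OC | intermediate (not isolated)
6 | (4S,5S,8E,12E)-4,5-epoxy-N-methoxy-N,5,9,13,17-pentamethyloctadeca-8,12,16-trienamide | CC(C)=CCC/C(C)=C/CC/C(C)=C/CC[C@]1(C)O[C@H]1CCC(=O)N(C)OC | intermediate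
7 | vinylmagnesium bromide | C=C[Mg]Br | starting material
8 | bromomagnesium alkoxide of the tetrahedral adduct of 6 and 7 (hemiaminal carbon unassigned) | CC(C)=CCC/C(C)=C/CC/C(C)=C/CC[C@]1(C)O[C@H]1CCC(C=C)(O[Mg]Br)N(C)OC | intermediate (not isolated)
9 | (6S,7S,10E,14E)-6,7-epoxy-7,11,15,19-tetramethylicosa-1,10,14,18-tetraen-3-one | CC(C)=CCC/C(C)=C/CC/C(C)=C/CC[C@]1(C)O[C@H]1CCC(=O)C=C | intermediate
10 | (4Z,8S,9S,12E,16E)-8,9-epoxy-9,13,17,21-tetramethyl-5-(trimethylsilyloxy)docosa-1,4,12,16,20-pentaene | CC(C)=CCC/C(C)=C/CC/C(C)=C/CC[C@]1(C)O[C@H]1CC/C(O[Si](C)(C)C)=C/CC=C | intermediate (key-step precursor)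
11 | chloro(methyl)aluminium alkoxide of 12 | CC(C)=CCC/C(C)=C/CC/C(C)=C/CC[C@@]1(C)[C@H](CC=C)C(=O)CC[C@@H]1O[Al](C)Cl | intermediate (not isolated)
12 | (2S,3S,4S)-4-hydroxy-3-methyl-2-(prop-2-enyl)-3-[(3E,7E)-4,8,12-trimethyltrideca-3,7,11-trienyl]cyclohexan-1-one | CC(C)=CCC/C(C)=C/CC/C(C)=C/CC[C@@]1(C)[C@H](CC=C)C(=O)CC[C@@H]1O | intermediate (key-step product)
13 | diethyl (1-cyanoethyl)phosphonate | CCOP(=O)(OCC)C(C)C#N | starting material
14 | sodium salt of the carbanion of 13 | CCOP(=O)(OCC)[C-](C)C#N.[Na+] | intermediate (not isolated)
15 | (2Z)-2-[(2R,3S,4S)-4-hydroxy-3-methyl-2-(prop-2-enyl)-3-homofarnesylcyclohexylidene]propanenitrile | CC(C)=CCC/C(C)=C/CC/C(C)=C/CC[C@@]1(C)[C@H](CC=C)/C(=C(/C)C#N)CC[C@@H]1O | intermediate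
16 | (2Z)-2-[(2R,3S)-3-methyl-4-oxo-2-(prop-2-enyl)-3-homofarnesylcyclohexylidene]propanenitrile | CC(C)=CCC/C(C)=C/CC/C(C)=C/CC[C@@]1(C)[C@H](CC=C)/C(=C(/C)C#N)CCC1=O | intermediate
17 | (2Z)-2-[(2R,3S,4S)-4-hydroxy-3,4-dimethyl-2-(prop-2-enyl)-3-homofarnesylcyclohexylidene]propanenitrile | CC(C)=CCC/C(C)=C/CC/C(C)=C/CC[C@@]1(C)[C@H](CC=C)/C(=C(/C)C#N)CC[C@]1(C)O | intermediate
18 | B-alkyl-9-borabicyclo[3.3.1]nonane adduct of 17 (boron on C3) | CC(C)=CCC/C(C)=C/CC/C(C)=C/CC[C@@]1(C)[C@H](CCCB2C3CCCC2CCC3)/C(=C(/C)C#N)CC[C@]1(C)O | intermediate (not isolated)
19 | (2Z)-2-[(2R,3S,4S)-4-hydroxy-2-(3-hydroxypropyl)-3,4-dimethyl-3-homofarnesylcyclohexylidene]propanenitrile | CC(C)=CCC/C(C)=C/CC/C(C)=C/CC[C@@]1(C)[C@H](CCCO)/C(=C(/C)C#N)CC[C@]1(C)O | intermediate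
20 | N-(diisobutylaluminio) aldimine of 21 with both hydroxyls as diisobutylaluminium alkoxides | CC(C)=CCC/C(C)=C/CC/C(C)=C/CC[C@@]1(C)[C@H](CCCO[Al](CC(C)C)CC(C)C)/C(=C(/C)C=N[Al](CC(C)C)CC(C)C)CC[C@]1(C)O[Al](CC(C)C)CC(C)C | intermediate (not isolated)
21 | iridal, (2Z)-2-[(2R,3S,4S)-4-hydroxy-2-(3-hydroxypropyl)-3,4-dimethyl-3-[(3E,7E)-4,8,12-trimethyltrideca-3,7,11-trienyl]cyclohexylidene]propanal | CC(C)=CCC/C(C)=C/CC/C(C)=C/CC[C@@]1(C)[C@H](CCCO)/C(=C(/C)C=O)CC[C@]1(C)O | target

## Step count and least certain steps

Total step count: 11. Longest linear sequence: 11 steps, from geranylgeraniol 1.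

**Step 6 (key step).** The activated epoxide may rearrange by hydride shift from C10 to C11 before the C–C bond forms, the enol silane may be protodesilylated, the enol oxygen may attack in place of carbon, or closure may occur 5-exo at C10. Fallback, setting out from 6 and coming back at 12: the enol silane is replaced by the stable enol of a β-keto ester, and the allyl group is moved to C6 only after the ring is closed. Weinreb amide 6 is acylated onto the lithium enolate of allyl acetate (LiN(i-Pr)2, THF, −78 °C) to give the allyl β-keto ester F1. Treatment with SnCl4 in CH2Cl2 at low temperature lets the enol carbon C6 open the epoxide at C11, a β-keto ester being an established terminating group of cationic epoxide cyclisations, to give the cyclised allyl 2-oxocyclohexanecarboxylate F2. Pd(PPh3)4 in THF then effects the Tsuji decarboxylative allylation, which delivers the allyl group to C6 with loss of CO2. Brief treatment with DBU settles C6 in the equatorial configuration of 12.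

**Step 5.** Addition through the s-trans conformer would erode the enol geometry, and the trimethylsilyl enol ether may hydrolyse on work-up. Fallback, setting out from 9 and coming back at 12: C6 is corrected after ring closure instead of being controlled before it. Any (E)-enol silane F3 in the mixture is cyclised together with 10 under the conditions of step 6. Through the same chair it gives the C6 epimer of the hydroxy ketone F4, with axial allyl. Because C6 is α to the ketone, the mixture is then equilibrated with DBU in toluene, which should favour 12 with its all-equatorial allyl, chain and hydroxyl; remaining epimer is separated and resubmitted.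

**Step 7.** Addition of the phosphonate carbanion to the α-branched ketone may be slow at a temperature where enolisation towards C6, poor control of the alkene geometry, or drift of the double bond out of conjugation set in. Fallback, setting out from 12 and coming back at 15: phosphorus is exchanged for silicon so that the C–C bond forms irreversibly at −78 °C. Propionitrile is silylated (LiN(i-Pr)2, Me3SiCl) to 2-(trimethylsilyl)propanenitrile F5. Its lithium derivative (LiN(i-Pr)2, THF, −78 °C, excess to cover the free hydroxyl) adds to the C7 ketone of 12, and the β-silyl alkoxide collapses in a Peterson elimination to 15 on warming. The geometric isomers are separated if needed.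

**Step 9.** Once C7 is trigonal the ring can flip to relieve allylic strain, which may weaken the facial preference at C10; over-addition to the nitrile is a lesser concern. Fallback, setting out from 16 and coming back at 17: the methyl group is introduced as a methylene carbon followed by hydride. Ketone 16 is converted into the spiro-epoxide F6 by Corey–Chaykovsky methylene transfer. The kinetically controlled sulfonium ylide (Me3SI, KN(SiMe3)2, THF) and the reversibly adding sulfoxonium ylide (Me3S(O)I, NaH, DMSO) generally deliver the methylene carbon with opposite facial preference, so the one that places CH2 on the chain face is chosen. LiBHEt3 in THF at 0 °C then opens F6 at the CH2 carbon to give 17.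

## Further compounds

F1 | step 6 | allyl (6S,7S,10E,14E)-6,7-epoxy-7,11,15,19-tetramethyl-3-oxoicosa-10,14,18-trienoate | CC(C)=CCC/C(C)=C/CC/C(C)=C/CC[C@]1(C)O[C@H]1CCC(=O)CC(=O)OCC=C
F2 | step 6 | allyl (2S,3S)-3-hydroxy-2-methyl-6-oxo-2-homofarnesylcyclohexane-1-carboxylate (C1 epimerisable, unassigned) | CC(C)=CCC/C(C)=C/CC/C(C)=C/CC[C@@]1(C)C(C(=O)OCC=C)C(=O)CC[C@@H]1O
F3 | step 5 | (4E,8S,9S,12E,16E)-8,9-epoxy-9,13,17,21-tetramethyl-5-(trimethylsilyloxy)docosa-1,4,12,16,20-pentaene | CC(C)=CCC/C(C)=C/CC/C(C)=C/CC[C@]1(C)O[C@H]1CC/C(O[Si](C)(C)C)=C\CC=C
F4 | step 5 | (2R,3S,4S)-4-hydroxy-3-methyl-2-(prop-2-enyl)-3-homofarnesylcyclohexan-1-one (C6 epimer of 12) | CC(C)=CCC/C(C)=C/CC/C(C)=C/CC[C@@]1(C)[C@@H](CC=C)C(=O)CC[C@@H]1O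
F5 | step 7 | 2-(trimethylsilyl)propanenitrile | CC(C#N)[Si](C)(C)C
F6 | step 9 | spiro-epoxide at C10 of 16 (oxygen on the face of the C11 methyl, CH2 on the chain face) | CC(C)=CCC/C(C)=C/CC/C(C)=C/CC[C@@]1(C)[C@H](CC=C)/C(=C(/C)C#N)CC[C@@]12CO2
A1 | alternative 1 | ethyl (E)-keto enoate, acyclic precursor of A2 with the C6 and C7 stereocentres | CCOC(=O)/C=C(\C)[C@H](CCCOCc1ccc(OC)cc1)[C@@H](O[Si](C)(C)C(C)(C)C)CCC(C)=O
A2 | alternative 1 | cyclohexanol with C10 tertiary alcohol, C11 quaternary centre and acetate arm | CCOC(=O)C[C@@]1(C)[C@H](CCCOCc2ccc(OC)cc2)[C@@H](O[Si](C)(C)C(C)(C)C)CC[C@]1(C)O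
A3 | alternative 2 | (S)-3,4-dimethyl-4-(triethylsilyloxy)cyclohex-2-en-1-one | CC1=CC(=O)CC[C@]1(C)O[Si](CC)(CC)CC
A4 | alternative 2 | homofarnesyl iodide, (3E,7E)-1-iodo-4,8,12-trimethyltrideca-3,7,11-triene | CC(C)=CCC/C(C)=C/CC/C(C)=C/CCI
A5 | alternative 2 | 2-allyl-3-homofarnesyl-3,4-dimethyl-4-(triethylsilyloxy)cyclohexanone | CC(C)=CCC/C(C)=C/CC/C(C)=C/CC[C@@]1(C)[C@H](CC=C)C(=O)CC[C@]1(C)O[Si](CC)(CC)CC
A6 | alternative 3 | acyclic (Z)-enol triflate of the 2-methyl β-keto ester carrying the C10 silyl ether, the C11 quaternary centre and the (E)-alkenol arm | CCOC(=O)/C(C)=C(\OS(=O)(=O)C(F)(F)F)CC[C@H](O[Si](CC)(CC)CC)[C@@](C)(CC/C=C(\C)CC/C=C(\C)CCC=C(C)C)/C=C/CCO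
A7 | alternative 3 | cyclised tetrasubstituted enoate with C3 aldehyde and C10 triethylsilyl ether | CC(C)=CCC/C(C)=C/CC/C(C)=C/CC[C@@]1(C)[C@H](CCC=O)/C(=C(/C)C(=O)OCC)CC[C@@H]1O[Si](CC)(CC)CC
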